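## Retrosynthetic overview

1. The target is the C2-symmetric (2R,3R,2''R,3''R)-3,3''-biflavanone, with H-2 and H-3 cis in both rings C. The four phenols are freed last from benzyl ethers.
2. The strategy rests on the chain O1–C2–C3–C3''–C2''–O1'' that joins the two rings C, with the acyl carbons C4 and C4'' on C3 and C3''. This chain is atom for atom the core of a 2,6-diaryl-3,7-dioxabicyclo[3.3.0]octane-4,8-dione, and an exo aryl group on that bicycle becomes a 2,3-cis pair once O1 and C4 of the same half are tied into ring C.
3. Both O1–C8a bonds are disconnected (intramolecular SNAr on aryl fluorides, C2–O untouched), as are both C4–C4a bonds (aryllithium opening of the two lactone carbonyls). This leads back to the resolved bis-lactone and a 2-fluoro-4,6-bis(benzyloxy)phenyl anion made from 1,3,5-trifluorobenzene.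
4. The bis-lactone is disconnected at C3–C3'' and at both C2–O bonds, back to two molecules of 4-methoxycinnamic acid (one-electron oxidative dimerisation).
5. Ring order: the two γ-lactones form together as a temporary template carrying all four stereocentres, both are then opened, and the two rings C close together. Rings A and B are bought as arenes.

Key step: step 1

Remark on the chemistry: 2 forms as a racemate and is written with the SMILES of the enantiomer that is carried on; 12 is written as the open diketo diol, although it may rest partly as its bis-hemiketal, because base converts both forms into the same dialkoxide.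

## Route

Step 1
Reactants: 1 4-methoxycinnamic acid (two molecules)
Product: 2 rac-(1R*,2R*,5R*,6R*)-2,6-bis(4-methoxyphenyl)-3,7-dioxabicyclo[3.3.0]octane-4,8-dione (cis-fused, both aryl groups exo)
Conditions: Tl(OCOCF3)3 (0.55 equiv), BF3·OEt2, CF3CO2H–CH2Cl2, −20 → 0 °C
Reagents that add atoms: none
Why: Trivalent thallium removes one electron from the anisyl-conjugated alkene of 1; the radical cation carries its spin mainly on the carbon α to the carboxyl group and bonds there to the α-carbon of a second molecule, and loss of the second electron leaves a 4-methoxybenzylic cation at each end of the new C–C bond. The closest known reaction type is exactly this one, the oxidative dimerisation of 4-alkoxycinnamic acids to 2,6-diaryl-3,7-dioxabicyclo[3.3.0]octane-4,8-diones, the non-phenolic relative of the 8–8' coupling of ferulic acid. Each of the two γ-lactone rings closes 5-exo-trig, the carboxyl oxygen of one half adding to the cationic benzylic carbon of the other half, since capture within the same half would need a four-membered ring. The bridgehead centres C1 and C5 are controlled by the ring fusion: only the like-configured dimer can close both five-membered rings, and then only cis-fused, so an unlike-coupled dimer costs material but cannot contaminate 2. The benzylic centres C2 and C6 are controlled by the fold of the bicycle, which places both aryl groups on the convex face next to the bridgehead hydrogens, and because 4-methoxybenzylic C–O bonds ionise reversibly in this acidic medium the exo,exo isomer is also the product of equilibration. The step needs α,α regioselectivity, secured by the spin distribution and by the para-methoxy stabilisation of the cations, and exo,exo diastereoselectivity, secured by the bicycle; nothing in it distinguishes the enantiomers, so 2 should form as the racemate.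

Step 2
Reactants: 2 rac-bis-lactone
Product: 3 (1R,2R,5R,6R)-2,6-bis(4-methoxyphenyl)-3,7-dioxabicyclo[3.3.0]octane-4,8-dione (single enantiomer)
Conditions: preparative SFC, immobilised amylose tris(3,5-dimethylphenylcarbamate) phase, CO2–iPrOH, 35 °C
Reagents that add atoms: none
Why: Resolution by chromatography on a chiral stationary phase makes or breaks no bond, a rigid C2-symmetric diaryl bis-lactone is a good candidate for it, and the all-R fraction is to be identified by anomalous-dispersion X-ray diffraction (Cu Kα) or by comparing measured and computed ECD curves.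

Step 3
Reactants: 4 1,3,5-trifluorobenzene; 5 benzyl alcohol (2.2 equiv)
Product: 8 1,3-bis(benzyloxy)-5-fluorobenzene, via sodium benzyloxide 6 (not isolated), via 1-(benzyloxy)-3,5-difluorobenzene 7 (not isolated)
Conditions: 5, NaH (2.2 equiv), NMP, 0 °C → rt until H2 evolution ends; then 4, sealed vessel, 60 → 110 °C
Reagents that add atoms: none
Why: This is a twofold SNAr in which each C–F carbon is activated inductively by the meta halogens, and every alkoxy group that enters slows the next substitution, so the stoichiometry should stop the sequence at the bis-ether.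

Step 4
Reactants: 8 1,3-bis(benzyloxy)-5-fluorobenzene
Product: 9 1,5-bis(benzyloxy)-2-bromo-3-fluorobenzene
Conditions: NBS (1.0 equiv), MeCN, 0 °C → rt, dark
Reagents that add atoms: N-bromosuccinimide, O=C1CCC(=O)N1Br
Why: In this electrophilic aromatic bromination the two equivalent positions para to one benzyloxy group and ortho to the other (next to the small fluorine) should be preferred over the position flanked by two benzyloxy groups, as is usual for resorcinol diethers.

Step 5
Reactants: 9 1,5-bis(benzyloxy)-2-bromo-3-fluorobenzene (2.3 equiv); 3 (1R,2R,5R,6R)-bis-lactone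
Product: 12 (2R,3R)-1,4-bis[2,4-bis(benzyloxy)-6-fluorophenyl]-2,3-bis[(R)-hydroxy(4-methoxyphenyl)methyl]butane-1,4-dione, via aryllithium 10 (not isolated), via dilithium bis-lactolate 11 (not isolated)
Conditions: 9, n-BuLi (2.2 equiv), THF, −78 °C; then 3 in THF, −78 °C; AcOH in THF, −78 °C; buffered work-up, Et3N-deactivated silica
Reagents that add atoms: none
Why: This is the mono-addition of an aryllithium to a lactone, as used to make lactols in C-aryl glycoside synthesis: Br/Li exchange at −78 °C outruns loss of LiF, the tetrahedral lithium lactolates persist in the cold so that no ketone meets a second equivalent, attack at the carbonyl carbons leaves all four stereocentres untouched, and the cold acid quench forestalls base-induced β-elimination.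

Step 6
Reactants: 12 diketo diol
Product: 15 (2R,2'R,3R,3'R)-5,5',7,7'-tetrakis(benzyloxy)-2,2'-bis(4-methoxyphenyl)-2,2',3,3'-tetrahydro-4H,4'H-[3,3'-bichromene]-4,4'-dione, via dilithium dialkoxide 13 (not isolated), via half-closed lithium alkoxide 14 (not isolated)
Conditions: LiN(SiMe3)2 (2.0 equiv), THF–DMPU, −78 → 0 °C (warmed only as far as conversion requires); pH 7 phosphate buffer
Reagents that add atoms: none
Why: This is an intramolecular SNAr through a Meisenheimer adduct stabilised by the ortho ketone, in which each benzylic alkoxide reaches the C–F carbon of the aryl ketone of its own half through a six-membered transition state (the other aryl fluoride would need a seven-membered one), the C2–O bond is never broken so C2 is retained, and base that is limited to two equivalents and consumed as LiF in the cold leaves little room for enolisation at C3 or retro-aldol cleavage, so the 2,3-cis relationship inherited from the exo aryl groups of 3 should survive.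

Step 7
Reactants: 15 tetra-O-benzyl biflavanone
Product: 16 (2R,2'R,3R,3'R)-5,5',7,7'-tetrahydroxy-2,2'-bis(4-methoxyphenyl)-2,2',3,3'-tetrahydro-4H,4'H-[3,3'-bichromene]-4,4'-dione (target)
Conditions: H2 (1 atm), Pd/C (10 wt % Pd), THF–MeOH, rt
Reagents that add atoms: none
Why: Hydrogenolysis of the four benzyl aryl ethers on palladium metal runs under neutral conditions, under which the methyl ethers, the aryl ketones and the hindered ring C C2–O1 bond react much more slowly and neither C2 nor C3 can epimerise.

## Compound list

1 | 4-methoxycinnamic acid | COc1ccc(/C=C/C(=O)O)cc1 | starting material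
2 | rac-(1R*,2R*,5R*,6R*)-2,6-bis(4-methoxyphenyl)-3,7-dioxabicyclo[3.3.0]octane-4,8-dione (racemate, drawn as the enantiomer carried on) | O=C1O[C@@H](c2ccc(OC)cc2)[C@H]2[C@@H]1[C@H](c1ccc(OC)cc1)OC2=O | intermediate
3 | (1R,2R,5R,6R)-2,6-bis(4-methoxyphenyl)-3,7-dioxabicyclo[3.3.0]octane-4,8-dione (single enantiomer) | O=C1O[C@@H](c2ccc(OC)cc2)[C@H]2[C@@H]1[C@H](c1ccc(OC)cc1)OC2=O | intermediate
4 | 1,3,5-trifluorobenzene | Fc1cc(F)cc(F)c1 | starting material
5 | benzyl alcohol | OCc1ccccc1 | starting material
6 | sodium benzyloxide | [Na+].[O-]Cc1ccccc1 | intermediate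
7 | 1-(benzyloxy)-3,5-difluorobenzene | Fc1cc(F)cc(OCc2ccccc2)c1 | intermediate
8 | 1,3-bis(benzyloxy)-5-fluorobenzene | Fc1cc(OCc2ccccc2)cc(OCc2ccccc2)c1 | intermediate
9 | 1,5-bis(benzyloxy)-2-bromo-3-fluorobenzene | Fc1cc(OCc2ccccc2)cc(OCc2ccccc2)c1Br | intermediate
10 | [2,4-bis(benzyloxy)-6-fluorophenyl]lithium | [Li]c1c(F)cc(OCc2ccccc2)cc1OCc1ccccc1 | intermediate
11 | dilithium bis-lactolate: 4,8-bis[2,4-bis(benzyloxy)-6-fluorophenyl]-2,6-bis(4-methoxyphenyl)-3,7-dioxabicyclo[3.3.0]octane-4,8-diolate (configuration at C4 and C8 left open) | [Li+].[Li+].[O-]C1(c2c(F)cc(OCc3ccccc3)cc2OCc2ccccc2)O[C@@H](c2ccc(OC)cc2)[C@H]2[C@@H]1[C@H](c1ccc(OC)cc1)OC2([O-])c1c(F)cc(OCc2ccccc2)cc1OCc1ccccc1 | intermediate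
12 | (2R,3R)-1,4-bis[2,4-bis(benzyloxy)-6-fluorophenyl]-2,3-bis[(R)-hydroxy(4-methoxyphenyl)methyl]butane-1,4-dione | COc1ccc([C@H](O)[C@H](C(=O)c2c(F)cc(OCc3ccccc3)cc2OCc2ccccc2)[C@@H](C(=O)c2c(F)cc(OCc3ccccc3)cc2OCc2ccccc2)[C@@H](O)c2ccc(OC)cc2)cc1 | intermediate
13 | dilithium dialkoxide of 12 | [Li+].[Li+].COc1ccc([C@H]([O-])[C@H](C(=O)c2c(F)cc(OCc3ccccc3)cc2OCc2ccccc2)[C@@H](C(=O)c2c(F)cc(OCc3ccccc3)cc2OCc2ccccc2)[C@@H]([O-])c2ccc(OC)cc2)cc1 | intermediate
14 | lithium (1R,2R)-3-[2,4-bis(benzyloxy)-6-fluorophenyl]-2-[(2R,3R)-5,7-bis(benzyloxy)-2-(4-methoxyphenyl)-4-oxochroman-3-yl]-1-(4-methoxyphenyl)-3-oxopropan-1-olate (one ring C closed) | [Li+].COc1ccc([C@@H]2Oc3cc(OCc4ccccc4)cc(OCc4ccccc4)c3C(=O)[C@@H]2[C@@H](C(=O)c2c(F)cc(OCc3ccccc3)cc2OCc2ccccc2)[C@@H]([O-])c2ccc(OC)cc2)cc1 | intermediate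
15 | (2R,2'R,3R,3'R)-5,5',7,7'-tetrakis(benzyloxy)-2,2'-bis(4-methoxyphenyl)-2,2',3,3'-tetrahydro-4H,4'H-[3,3'-bichromene]-4,4'-dione | COc1ccc([C@@H]2Oc3cc(OCc4ccccc4)cc(OCc4ccccc4)c3C(=O)[C@@H]2[C@H]2C(=O)c3c(OCc4ccccc4)cc(OCc4ccccc4)cc3O[C@H]2c2ccc(OC)cc2)cc1 | intermediate
16 | (2R,2'R,3R,3'R)-5,5',7,7'-tetrahydroxy-2,2'-bis(4-methoxyphenyl)-2,2',3,3'-tetrahydro-4H,4'H-[3,3'-bichromene]-4,4'-dione | COc1ccc([C@@H]2Oc3cc(O)cc(O)c3C(=O)[C@@H]2[C@H]2C(=O)c3c(O)cc(O)cc3O[C@H]2c2ccc(OC)cc2)cc1 | target

## Step count and risks

Total step count: 7.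
Longest linear sequence: 5 steps (1, 2, 5, 6, 7). The arene branch 3, 4, 5, 6, 7 is equally long.

### Step 6 (double ring closure), the riskiest step

- **What may go wrong:** The β-keto alkoxide may fragment by retro-aldol cleavage of the C2–C3 bond, or exchange its charge with C3–H. Either could happen faster than attack on an aryl fluoride that is deactivated by two alkoxy groups and twisted out of conjugation with its ketone, and either process erodes the 2,3-cis relationship.
- **Fallback:** Addition–elimination is replaced by a palladium-catalysed intramolecular aryl etherification (Buchwald–Hartwig type). Here the alcohol is bound to divalent palladium and only an insoluble weak base is present.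
- **Where it leaves and rejoins:** It sets out from 3 and comes back to the route at 15.
- **Course:** 1-Bromo-3,5-difluorobenzene and 5, under the conditions of step 3, should give 1,3-bis(benzyloxy)-5-bromobenzene F1. N-Iodosuccinimide in MeCN should iodinate para to one benzyloxy group to give 1,5-bis(benzyloxy)-3-bromo-2-iodobenzene F2. I/Mg exchange with iPrMgCl·LiCl in THF at −40 °C should give [2,4-bis(benzyloxy)-6-bromophenyl]magnesium chloride F3, which does not yet collapse to an aryne at that temperature. Added to 3 (−40 → −10 °C, NH4Cl quench), it should give the dibromo diketo diol F4. Pd(OAc)2, 2-(di-tert-butylphosphino)-1,1'-binaphthyl and K3PO4 in toluene at 60 °C should then close both rings C with the C2–O bonds intact.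

### Step 5 (double opening of the bis-lactone)

- **What may go wrong:** The hindered aryllithium may act as a base on a bridgehead C–H α to a lactone carbonyl, after which β-elimination of the carboxylate of the neighbouring ring unzips the bicycle. The second addition may also stall, and the reagent may lose LiF if the temperature drifts.
- **Fallback:** Ring opening is separated from C–C bond formation.
- **Where it leaves and rejoins:** It sets out from 3 and comes back to the route at 12.
- **Course:** MeNH(OMe)·HCl and AlMe3 (CH2Cl2, 0 °C) form a weakly basic aluminium amide that should open both lactones to the bis(N-methoxy-N-methylamide) diol F5. Et3SiOSO2CF3 and 2,6-lutidine cap the alcohols at once, before relactonisation, to give the bis(triethylsilyl) ether diamide F6. Two equivalents of 10, made as in step 5, add at −78 °C to the amides, whose chelated tetrahedral adducts hold until the quench, to give the bis(triethylsilyl) ether diketone F7. HF·pyridine buffered with pyridine (THF, 0 °C) then frees 12.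

### Step 1 (oxidative dimerisation)

- **What may go wrong:** With only one alkoxy group the alkene is harder to oxidise, so electrophilic thallation of the ring, over-oxidation and unlike coupling may consume the material.
- **Fallback:** The same central bond is formed at the saturated acid level under auxiliary control, and the two C–O bonds are added afterwards. This also makes step 2 unnecessary.
- **Where it leaves and rejoins:** It sets out from 1 and comes back to the route at 3.
- **Course, up to the coupling:** Hydrogenation of 1 (H2, Pd/C, EtOAc) gives 3-(4-methoxyphenyl)propanoic acid F8. Pivaloyl chloride and Et3N, then the lithium salt of (4R)-4-isopropyl-1,3-oxazolidin-2-one, give the N-acyl oxazolidinone F9. LiN(iPr)2 (THF, −78 °C) followed by CuCl2 couples two Z-enolates oxidatively, each on the face away from its isopropyl group, to the (2S,3S)-bis-imide dimer F10.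
- **Course, from the dimer to 3:** LiOH and H2O2 remove the auxiliary to give (2S,3S)-2,3-bis(4-methoxybenzyl)butanedioic acid F11. Its arrangement in space is that of 3; the descriptor changes from S to R only because oxygen later enters at the benzylic carbons. PhI(OAc)2 and KBr (CH2Cl2, rt) then bring about benzylic C–H lactonisation twice. Each carboxyl group captures the benzylic position of the other half in a five-membered ring, with cis fusion and exo aryl groups enforced as in step 1.

Further compounds
F1 | step 6 | 1,3-bis(benzyloxy)-5-bromobenzene | Brc1cc(OCc2ccccc2)cc(OCc2ccccc2)c1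
F2 | step 6 | 1,5-bis(benzyloxy)-3-bromo-2-iodobenzene | Brc1cc(OCc2ccccc2)cc(OCc2ccccc2)c1I
F3 | step 6 | [2,4-bis(benzyloxy)-6-bromophenyl]magnesium chloride | Cl[Mg]c1c(Br)cc(OCc2ccccc2)cc1OCc1ccccc1
F4 | step 6 | (2R,3R)-1,4-bis[2,4-bis(benzyloxy)-6-bromophenyl]-2,3-bis[(R)-hydroxy(4-methoxyphenyl)methyl]butane-1,4-dione | COc1ccc([C@H](O)[C@H](C(=O)c2c(Br)cc(OCc3ccccc3)cc2OCc2ccccc2)[C@@H](C(=O)c2c(Br)cc(OCc3ccccc3)cc2OCc2ccccc2)[C@@H](O)c2ccc(OC)cc2)cc1
F5 | step 5 | (2R,3R)-2,3-bis[(R)-hydroxy(4-methoxyphenyl)methyl]-N,N'-dimethoxy-N,N'-dimethylbutanediamide | COc1ccc([C@H](O)[C@H](C(=O)N(C)OC)[C@@H](C(=O)N(C)OC)[C@@H](O)c2ccc(OC)cc2)cc1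
F6 | step 5 | (2R,3R)-N,N'-dimethoxy-2,3-bis[(R)-(4-methoxyphenyl)(triethylsilyloxy)methyl]-N,N'-dimethylbutanediamide | COc1ccc([C@H](O[Si](CC)(CC)CC)[C@H](C(=O)N(C)OC)[C@@H](C(=O)N(C)OC)[C@@H](O[Si](CC)(CC)CC)c2ccc(OC)cc2)cc1
F7 | step 5 | (2R,3R)-1,4-bis[2,4-bis(benzyloxy)-6-fluorophenyl]-2,3-bis[(R)-(4-methoxyphenyl)(triethylsilyloxy)methyl]butane-1,4-dione | COc1ccc([C@H](O[Si](CC)(CC)CC)[C@H](C(=O)c2c(F)cc(OCc3ccccc3)cc2OCc2ccccc2)[C@@H](C(=O)c2c(F)cc(OCc3ccccc3)cc2OCc2ccccc2)[C@@H](O[Si](CC)(CC)CC)c2ccc(OC)cc2)cc1
F8 | step 1 | 3-(4-methoxyphenyl)propanoic acid | COc1ccc(CCC(=O)O)cc1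
F9 | step 1 | (4R)-4-isopropyl-3-[3-(4-methoxyphenyl)propanoyl]-1,3-oxazolidin-2-one | COc1ccc(CCC(=O)N2[C@H](C(C)C)COC2=O)cc1
F10 | step 1 | (4R,4'R)-3,3'-[(2S,3S)-2,3-bis(4-methoxybenzyl)butanedioyl]bis(4-isopropyl-1,3-oxazolidin-2-one) | COc1ccc(C[C@H](C(=O)N2[C@H](C(C)C)COC2=O)[C@H](Cc2ccc(OC)cc2)C(=O)N2[C@H](C(C)C)COC2=O)cc1
F11 | step 1 | (2S,3S)-2,3-bis(4-methoxybenzyl)butanedioic acid | COc1ccc(C[C@H](C(=O)O)[C@H](Cc2ccc(OC)cc2)C(=O)O)cc1
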